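The pyranone ring is disconnected at C5–C6 and O1–C2. The C3–C4–C5 segment of the ring, together with both ethyl substituents, maps onto heptan-4-one; C2 is a lone carbon at the oxidation level of carbonic acid, supplied as CS2; C6 is the carbonyl carbon of the fatty acyl chain. The key step uses this pattern: the enolate of a heptan-4-one ketene dithioacetal is acylated at C5 by a chiral long-chain acid chloride, and the diketone formed closes the ring through its enol oxygen onto C2 with loss of methanethiol, in one flask. Its precursors are 3-[bis(methylsulfanyl)methylidene]heptan-4-one and (S)-11-acetoxydodecanoyl chloride; sulfur on C2 is exchanged for methoxide afterwards.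

Key step: step 6

Remark: ring numbering is O1, C2 (OMe), C3 (Et), C4 (C=O), C5 (Et), C6 (side chain); the side-chain center is S, and (S)-propylene oxide delivers it with the same descriptor because the Grignard reagent attacks only the CH2 carbon.

Step 1
Reactants: 1 heptan-4-one; 2 carbon disulfide
Product: 4 3-[bis(methylsulfanyl)methylidene]heptan-4-one, via dilithium ketene dithiolate 3 (not isolated)
Conditions: LiN(SiMe3)2 (1.0 equiv), THF, -78 °C; CS2 (1.0 equiv), -78 → 0 °C; LiN(SiMe3)2 (1.0 equiv), -78 °C; MeI (2.3 equiv), -78 °C → rt
Reagents that add atoms: iodomethane, CI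
Why: Dithiocarboxylation of the ketone enolate with CS2, a second deprotonation to dithiolate 3 and twofold S-methylation (alpha-oxo ketene dithioacetal synthesis) should work on a simple dialkyl ketone, and the symmetry of heptan-4-one leaves no regiochemical choice.

Step 2
Reactants: 5 10-bromodec-1-ene; 6 (S)-propylene oxide
Product: 8 (2S)-tridec-12-en-2-ol, via dec-9-enylmagnesium bromide 7 (not isolated)
Conditions: Mg, THF, 40 °C; then CuI (10 mol %), 6, THF, -30 → 0 °C; aq NH4Cl
Reagents that add atoms: none
Why: Copper-catalysed SN2 opening of a monosubstituted epoxide by a primary Grignard reagent takes place at the CH2 terminus, so the C–O stereocenter is not touched and its S configuration passes unchanged into 8, while CuI suppresses bromohydrin formation.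

Step 3
Reactants: 8 (2S)-tridec-12-en-2-ol
Product: 9 (2S)-tridec-12-en-2-yl acetate
Conditions: Ac2O, pyridine, DMAP (cat.), CH2Cl2, 0 °C → rt
Reagents that add atoms: acetic anhydride, CC(=O)OC(C)=O
Why: DMAP-catalysed acetylation of an unhindered secondary alcohol breaks only the O–H bond, so the configuration is retained and the hydroxyl is masked, as the group the target needs, against the oxidation that follows.

Step 4
Reactants: 9 (2S)-tridec-12-en-2-yl acetate
Product: 11 (11S)-11-acetoxydodecanoic acid, via acetoxy aldehyde 10 (not isolated)
Conditions: RuCl3·xH2O (3 mol %), NaIO4 (4.2 equiv), MeCN/EtOAc/H2O, rt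
Reagents that add atoms: sodium periodate, [Na+].[O-]I(=O)(=O)=O; water, O
Why: RuO4-catalysed oxidative cleavage of a terminal alkene with periodate as terminal oxidant should give the acid one carbon shorter through aldehyde 10, and the secondary acetate and the saturated chain are inert under these biphasic conditions.

Step 5
Reactants: 11 (11S)-11-acetoxydodecanoic acid
Product: 12 (11S)-11-acetoxydodecanoyl chloride
Conditions: (COCl)2 (1.3 equiv), DMF (cat.), CH2Cl2, 0 °C → rt; evaporate, use crude
Reagents that add atoms: oxalyl chloride, O=C(Cl)C(=O)Cl
Why: Vilsmeier-type activation with (COCl)2 and catalytic DMF converts the acid into the acid chloride under neutral conditions at room temperature, which leave the acetate and the remote stereocenter untouched.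

Step 6
Reactants: 4 3-[bis(methylsulfanyl)methylidene]heptan-4-one (2.1 equiv); 12 (11S)-11-acetoxydodecanoyl chloride (1.0 equiv)
Product: 15 (2S)-11-[3,5-diethyl-6-(methylsulfanyl)-4-oxo-4H-pyran-2-yl]undecan-2-yl acetate, via lithium enolate 13 (not isolated), via acylated diketone 14 (not isolated)
Conditions: 4, LiN(SiMe3)2 (2.0 equiv), THF, -78 °C; 12, -78 → -20 °C; then CF3CO2H (excess), CH2Cl2, 0 °C → rt (CH3SH vented through bleach)
Reagents that add atoms: none
Why: Deprotonation of 4 can take place only at the propyl CH2 next to the carbonyl, since the other alpha carbon is fully substituted, and the resulting enolate 13 attacks the acid chloride in a Claisen-type C-acylation that forms the C5–C6 bond; the second equivalent of 13 deprotonates the more acidic diketone 14 and re-acylates on carbon any enol ester formed by O-acylation. On acidification the enol oxygen of the new acyl group adds to the bis(methylsulfanyl) carbon, the beta carbon of the enone, and CH3SH is expelled (oxa-conjugate addition–elimination), which forms the O1–C2 bond. The closest known reaction type is the acylation of alpha-oxo ketene dithioacetal enolates followed by cyclocondensation to 2-(methylsulfanyl)-4-pyranones. The one ring closes in a 6-endo-trig mode, and loss of CH3SH to the conjugated 4-pyranone makes the closure irreversible. No stereocenter is formed, and the remote S center takes no part. The step needs C- over O-acylation and attack on the acid chloride in preference to the acetate, which the lithium counter-ion in THF at -78 °C, the twofold amount of enolate and the much higher reactivity of the acid chloride should secure; the regiochemistry is fixed because C2 already carries sulfur and C4 is already the ketone.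

Step 7
Reactants: 15 (2S)-11-[3,5-diethyl-6-(methylsulfanyl)-4-oxo-4H-pyran-2-yl]undecan-2-yl acetate
Product: 17 (2S)-11-[3,5-diethyl-6-(methanesulfonyl)-4-oxo-4H-pyran-2-yl]undecan-2-yl acetate, via sulfoxide 16 (not isolated)
Conditions: 3-ClC6H4CO3H (2.3 equiv), CH2Cl2, 0 °C → rt
Reagents that add atoms: 3-chloroperbenzoic acid, OOC(=O)c1cccc(Cl)c1
Why: Electrophilic sulfide oxidation by the peracid runs through sulfoxide 16 to the sulfone, while the electron-poor double bonds of the pyranone and the acetate should not react.

Step 8
Reactants: 17 (2S)-11-[3,5-diethyl-6-(methanesulfonyl)-4-oxo-4H-pyran-2-yl]undecan-2-yl acetate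
Product: 19 3,5-diethyl-2-[(10S)-10-hydroxyundecyl]-6-methoxy-4H-pyran-4-one, via methoxypyranone acetate 18 (not isolated)
Conditions: NaOMe (3 equiv), MeOH, 0 °C → rt; AcOH quench
Reagents that add atoms: sodium methoxide, C[O-].[Na+]
Why: C2 is the only ring carbon with a leaving group and is activated both by the C4 carbonyl and by the sulfonyl group, so methoxide adds there and expels methanesulfinate (addition–elimination of the SNAr type) to give 18 in the flask, and the excess methoxide, used on purpose to drive the exchange to completion, then removes the acetate by Zemplén-type transesterification so that one defined product is isolated and not an ester/alcohol mixture.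

Step 9
Reactants: 19 3,5-diethyl-2-[(10S)-10-hydroxyundecyl]-6-methoxy-4H-pyran-4-one
Product: 18 (2S)-11-(3,5-diethyl-6-methoxy-4-oxo-4H-pyran-2-yl)undecan-2-yl acetate (target)
Conditions: Ac2O, pyridine, DMAP (cat.), CH2Cl2, rt
Reagents that add atoms: acetic anhydride, CC(=O)OC(C)=O
Why: DMAP-catalysed acetylation of the only hydroxyl group breaks no bond at the stereocenter, so the S configuration is retained, and the methoxypyranone has no other site that is acylated.

Compound list
1 | heptan-4-one | CCCC(=O)CCC | starting material
2 | carbon disulfide | S=C=S | starting material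
3 | dilithium 2-ethyl-3-oxohex-1-ene-1,1-bis(thiolate) | [Li+].[Li+].CCCC(=O)C(CC)=C([S-])[S-] | intermediate (not isolated)
4 | 3-[bis(methylsulfanyl)methylidene]heptan-4-one | CCCC(=O)C(CC)=C(SC)SC | intermediate
5 | 10-bromodec-1-ene | C=CCCCCCCCCBr | starting material
6 | (S)-propylene oxide, (2S)-2-methyloxirane | C[C@H]1CO1 | starting material
7 | dec-9-enylmagnesium bromide | C=CCCCCCCCC[Mg]Br | intermediate (not isolated)
8 | (2S)-tridec-12-en-2-ol | C=CCCCCCCCCC[C@H](C)O | intermediate
9 | (2S)-tridec-12-en-2-yl acetate | C=CCCCCCCCCC[C@H](C)OC(C)=O | intermediate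
10 | (2S)-12-oxododecan-2-yl acetate | O=CCCCCCCCCC[C@H](C)OC(C)=O | intermediate (not isolated)
11 | (11S)-11-acetoxydodecanoic acid | OC(=O)CCCCCCCCC[C@H](C)OC(C)=O | intermediate
12 | (11S)-11-acetoxydodecanoyl chloride | O=C(Cl)CCCCCCCCC[C@H](C)OC(C)=O | intermediate
13 | lithium 3-[bis(methylsulfanyl)methylidene]hept-4-en-4-olate | [Li+].CCC=C([O-])C(CC)=C(SC)SC | intermediate (not isolated)
14 | (2S)-15-[bis(methylsulfanyl)methylidene]-13-ethyl-12,14-dioxoheptadecan-2-yl acetate (C13 unassigned, largely enolised) | CCC(C(=O)CCCCCCCCC[C@H](C)OC(C)=O)C(=O)C(CC)=C(SC)SC | intermediate (not isolated)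
15 | (2S)-11-[3,5-diethyl-6-(methylsulfanyl)-4-oxo-4H-pyran-2-yl]undecan-2-yl acetate | CCc1c(CCCCCCCCC[C@H](C)OC(C)=O)oc(SC)c(CC)c1=O | intermediate
16 | (2S)-11-[3,5-diethyl-6-(methanesulfinyl)-4-oxo-4H-pyran-2-yl]undecan-2-yl acetate (both configurations at sulfur) | CCc1c(CCCCCCCCC[C@H](C)OC(C)=O)oc(S(C)=O)c(CC)c1=O | intermediate (not isolated)
17 | (2S)-11-[3,5-diethyl-6-(methanesulfonyl)-4-oxo-4H-pyran-2-yl]undecan-2-yl acetate | CCc1c(CCCCCCCCC[C@H](C)OC(C)=O)oc(S(C)(=O)=O)c(CC)c1=O | intermediate
18 | (2S)-11-(3,5-diethyl-6-methoxy-4-oxo-4H-pyran-2-yl)undecan-2-yl acetate | CCc1c(CCCCCCCCC[C@H](C)OC(C)=O)oc(OC)c(CC)c1=O | target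
19 | 3,5-diethyl-2-[(10S)-10-hydroxyundecyl]-6-methoxy-4H-pyran-4-one | CCc1c(CCCCCCCCC[C@H](C)O)oc(OC)c(CC)c1=O | intermediate

Total step count: 9
Longest linear sequence: 8 steps (steps 2 to 9, from 10-bromodec-1-ene); step 1 is a one-step side branch that joins at step 6.

Steps most likely to fail

Step 6. The enolate may be acylated on oxygen, the acid chloride may be turned into a ketene by proton transfer, or the ring closure of the hindered, fully substituted enol may be so slow that the ketene dithioacetal is lost on work-up. The fallback forms the C5–C6 bond by aldol addition and oxidation in place of acylation, and sets out from 9 and 4. Ozonolysis of 9 (O3, CH2Cl2, -78 °C; PPh3) gives aldehyde 10, now isolated. Enolate 13 (from 4 with one equivalent of LiN(SiMe3)2, THF, -78 °C) adds to 10 to give the aldol adduct (2S)-15-[bis(methylsulfanyl)methylidene]-13-ethyl-12-hydroxy-14-oxoheptadecan-2-yl acetate F1 as a mixture of diastereomers, which is of no consequence. Dess–Martin periodinane (CH2Cl2, NaHCO3) oxidises F1 to diketone 14, and CF3CO2H closes the ring as before. The fallback comes back to the route at 15.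

Step 1. The second deprotonation or the second S-methylation may stay incomplete, the silylamide may attack CS2, or the ketone may condense with itself. The fallback brings in the thiocarbonyl carbon with one S-methyl group already attached and sets out from 1. The sodium enolate of 1 (NaH, DMF/hexane) is treated with dimethyl trithiocarbonate in a thio-Claisen-type condensation to give the isolable methyl 2-ethyl-3-oxohexanedithioate F2. S-Methylation of F2 (MeI, K2CO3, acetone) comes back to the route at 4.

Step 8. Incomplete exchange at the hindered C2, or attack of methoxide on C6 or C4 of the pyranone with ring opening during the exposure needed to remove the acetate, may erode the material. The fallback installs the C2 oxygen as hydroxide and methylates it afterwards, and sets out from 17. Aqueous LiOH (THF/H2O, 0 °C → rt) displaces the sulfinate and hydrolyses the acetate; the substitution product is at once deprotonated to an unreactive vinylogous carboxylate. Acidification gives 3,5-diethyl-4-hydroxy-6-[(10S)-10-hydroxyundecyl]-2H-pyran-2-one F3. Methyl triflate without base (CH2Cl2, 0 °C → rt; NaHCO3 work-up) methylates the ring carbonyl oxygen, the known regioselective route from 4-hydroxy-2-pyranones to 2-methoxy-4-pyranones. The fallback comes back to the route at 19, which is acetylated as in step 9.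

Further compounds
F1 | step 6 | (2S)-15-[bis(methylsulfanyl)methylidene]-13-ethyl-12-hydroxy-14-oxoheptadecan-2-yl acetate (C12 and C13 unassigned) | CCC(C(O)CCCCCCCCC[C@H](C)OC(C)=O)C(=O)C(CC)=C(SC)SC
F2 | step 1 | methyl 2-ethyl-3-oxohexanedithioate | CCCC(=O)C(CC)C(=S)SC
F3 | step 8 | 3,5-diethyl-4-hydroxy-6-[(10S)-10-hydroxyundecyl]-2H-pyran-2-one | CCC1=C(CCCCCCCCC[C@H](C)O)OC(=O)C(CC)=C1O
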